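The constants used here come from no measurement; no experiment stands behind them.

In this scheme each electrophile that reacts takes one nucleophile and sets free one acid, and that acid sits on a second nucleophile, as protonated nucleophile or idle adduct A, until the scavenger takes it.

electrophile 0.50 mM; nucleophile 1.00 mM (fed, over 0.40 s); scavenger 0.750 mM; time 3.0 s

    electrophile + nucleophile → acid set free + product (k1 = 500 L mol⁻¹ s⁻¹)
    nucleophile + acid set free ⇌ protonated nucleophile, settled at all times (K2 = 1.0 × 10⁶ L mol⁻¹)
    nucleophile + acid set free ⇌ idle adduct A, settled at all times (K3 = 1.5 × 10⁵ L mol⁻¹)
    acid set free + scavenger → scavenged by-product (k4 = 7200 L mol⁻¹ s⁻¹)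
    nucleophile + product ⇌ idle adduct B, settled at all times (K5 = 1700 L mol⁻¹)

- part of the electrophile that has reacted at 3.0 s
- share of free nucleophile in free nucleophile and protonated nucleophile together, at 3.0 s

- what is said of product includes idle adduct B
- what is said of acid set free includes idle adduct A
- run time (flask): 3.0 s

1. Let x be the electrophile reacted. We carry the two-nucleophile ceiling, the part of the electrophile that the nucleophile charge can pay for at two per turnover: 100 %. By this count neither reagent is the limiting reagent here.
2. Upper bound: we count the whole charge as present from the midpoint of the feed and ignore idle adduct B. Free nucleophile then stays at two per electrophile left, the decay is second order, and the turnover count N = 2·k1·cA·t, with cA the electrophile charged and t the time on the clock, is 1.40. With c, the part of the electrophile reacted, equal to N/(1+N), c lies below 58.3 %.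
3. Lower bound: we start the clock at the end of the feed and divide the rate by 1 + K5·x, taking x from step 2. That factor is 1.50, so N = 0.869 and c lies above 46.5 %.
4. At the middle of the bracket, x = 0.262 mM. Free nucleophile then lies between 0.329 mM and 0.476 mM. Protonated nucleophile is 0.228 mM, so at this x fr, the share of free nucleophile in free and protonated nucleophile together, lies above 59.1 % and below 67.6 %.
5. Free acid of about x/((K2+K3)·0.329 mM) lets the scavenger take about 4.28 % of the turnovers, an allowance we leave out of step 2, so that upper bound holds only up to this allowance.

The forecast gives 55 % and 60 %, holding that “each electrophile consumed effectively takes two nucleophiles”. Both numbers stand inside our brackets.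

The simulation gives 54.7 % and 60.4 %, also inside.

In the flask the scavenger's half-life through its reaction with acid set free is 150 s at 3.00 s, longer than the electrophile's through its reaction with nucleophile, 2.1 s at 1.00 s. At 3.00 s the flask holds 0.00492 mM of scavenged by-product beside 0.233 mM of protonated nucleophile, and its conversion stands below the ceiling of 100 %. In the neighbour charged with 0.40 mM of nucleophile the ceiling is 40.0 %, and that flask reaches 26.4 %, with 99.2 % of its scavenger left.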